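The runs come from a simulation from invented constants; the scatter is artificial.

1. I could not let the protic impurity quench more starting material than was charged of it, since each molecule takes one. So I divided [protic impurity] at the start by the whole charge of starting material, which for red gave 6.25%. This ratio is the sacrifice share, the ceiling on quenched substrate in percent of the charge.

| flask | starting material | protic impurity | enzyme | remark | time |
|---|---|---|---|---|---|
| north-east | 0.025 M (in portions, 3) | 0.038 M | 5 µM | run made earlier; portions every 15 min |  |
| south | 0.025 M (in portions, 3) | 0.013 M | 5 µM | run made earlier; portions every 15 min |  |
| amber | 0.025 M (in portions, 3) | 0.0250 M | 5.0 µM | the portions of starting material follow each other after 15 min, the first at the start | 50 min |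
| blue | 0.050 M (in portions, 3) | 0.0250 M | 5.0 µM | the portions of starting material follow each other after 15 min, the first at the start | 50 min |
| grey | 0.10 M (in portions, 3) | 0.0250 M | 5.0 µM | the portions of starting material follow each other after 15 min, the first at the start | 50 min |
| green | 0.20 M (in portions, 3) | 0.0250 M | 5.0 µM | the portions of starting material follow each other after 15 min, the first at the start | 50 min |
| red | 0.40 M (in portions, 3) | 0.0250 M | 5.0 µM | the portions of starting material follow each other after 15 min, the first at the start | 50 min |

| run | time / min | target / % | starting material / % |
|---|---|---|---|
| north-east | 4.00 | 5.0 | 0 |
| north-east | 8.00 | 5.9 | 0.2 |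
| north-east | 12.0 | 5.5 | 0 |
| north-east | 20.0 | 9.3 | 0 |
| south | 4.00 | 10.9 | 2.9 |
| south | 8.00 | 12.3 | 0 |
| south | 12.0 | 12.6 | 0.5 |
| south | 20.0 | 20.9 | 5.0 |

(standard deviation of a reading: 0.5 percentage points)

- the earlier runs were read with a standard deviation of 0.5 percentage points
- what may be going on: starting material + protic impurity -> quenched substrate; starting material -> uncatalysed product; starting material + enzyme -> target + enzyme; 2 enzyme <-> resting dimer
- "hardly changes" means that all values lie within two and a half points (for a concentration: within two and a half percent of the largest)

- amount of target at the end, in percent of the starting material charged for amber, blue, grey, green, red, in this order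
- how the row runs (falls all the way / rises, then falls / falls, then rises / hardly changes / rises all the way)

2. Each portion was a third of the charge. In the south run, the reading of 12.6% target at 12.0 min was 37.8% of the first portion. In the north-east run, with more protic impurity, the reading of 5.5% was 16.5%.

3. My first extreme held [protic impurity] at one mean value instead of its falling curve, a pseudo-first-order picture. The reciprocal of the target share then rises in a straight line with [protic impurity]. The amber charge of 0.0250 M lies midway between the two runs, so I averaged the reciprocals and got 23.0% for the first portion in amber, a share I then carried over to the whole charge as a rough estimate.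

4. My second extreme spent the protic impurity at once, so the flask paid its sacrifice share and the rest divided between enzyme and uncatalysed path. I expected red to come close to this, because one portion there held 0.133 M, more than the 0.0250 M of protic impurity. That left a ceiling of 93.8% for target in red, but the runs showed no charge above 0.025 M, so I could not read how that remainder would divide.

5. The forecast gave 19%, 29%, 40%, 47% and 51%, and its shape was: rises all the way. Its grounds were: “At high charge it is gone in the first portion, and the yield approaches the enzyme/uncatalysed split, about 50%.” At amber it stood lower than my estimate for the whole charge.

6. The flasks gave 22.9%, 36.7%, 45.8%, 34.8% and 15.2%, so the row ran: rises, then falls. It turned at 0.094 M.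

    starting material + protic impurity → quenched substrate (k = 36.0 L mol⁻¹ min⁻¹)
    starting material → uncatalysed product (k = 0.0450 min⁻¹)
    starting material + enzyme → target + enzyme, rate k3*[starting material]*[enzyme]/(1 + ([starting material]/Km3) + ([starting material]/Ksi3)^2) (12.0 mM, 37.0 mM, k = 67000 L mol⁻¹ min⁻¹)
    2 enzyme ⇌ resting dimer (K = 1.30 × 10⁵ L mol⁻¹, k = 9800 L mol⁻¹ min⁻¹)

In red, the sacrifice share of 6.25% stood against 6.25% of quenched substrate at 50.0 min. The remainder of 93.8% held 15.2% target, 60.9% uncatalysed product and 17.6% starting material. In grey, the sacrifice share was 25.0%, and quenched substrate stood at 25.0% at 50.0 min.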